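**Retrosynthetic overview**

- The C9 acetate is taken back to the 7,9-diol and then to a C9 triisopropylsilyl ether, so the last two steps only adjust the C9 oxygen.
- Key disconnection: the C7–C1 (ring A) bond. C7, the benzylic carbinol carbon, is bonded to C1 of ring A (3,4,5-trimethoxyphenyl) and sits next to C8, which carries the ether oxygen of ring B flanked by two methoxy groups. A C7 aldehyde and this C8 oxygen can hold magnesium in a five-membered chelate, so the fixed C8 centre directs aryl addition to C7.
- The C8–O (ring B) bond is made by Mitsunobu inversion of an (S)-glycerate C2 hydroxyl with 4-allyl-2,6-dimethoxyphenol, so C8 comes from the chiral pool.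
- No ring is formed; rings A and B are bought intact.

Key step: step 6

Remark: neolignan numbering is used (C7 benzylic CHOH, C8 aryloxy-bearing CH, C9 CH2O; ring A = 3,4,5-trimethoxyphenyl, ring B = 4-allyl-2,6-dimethoxyphenyl). The target is the 7R,8R (threo) isomer, and the (S)-glycerate acetonide is assumed to be purchasable in high enantiomeric purity.

**Route**

Step 1
Reactants: 1 methyl (S)-2,2-dimethyl-1,3-dioxolane-4-carboxylate
Product: 2 methyl (S)-2,3-dihydroxypropanoate
Conditions: Amberlyst-15 (H+ resin, cat.), MeOH, rt; filter, concentrate, repeat once from fresh MeOH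
Reagents that add atoms: none
Why: Acid-catalysed acetonide methanolysis (transketalisation) in excess methanol should free the 1,2-diol, while the methyl ester only undergoes degenerate exchange and the C2 centre is not touched.

Step 2
Reactants: 2 methyl (S)-2,3-dihydroxypropanoate
Product: 3 methyl (S)-2-hydroxy-3-[(triisopropylsilyl)oxy]propanoate
Conditions: i-Pr3SiCl (1.05 equiv), imidazole (2.2 equiv), CH2Cl2, 0 °C → rt
Reagents that add atoms: triisopropylsilyl chloride, CC(C)[Si](Cl)(C(C)C)C(C)C
Why: Silyl ether formation with a bulky trialkylsilyl chloride should be strongly selective for the primary hydroxyl over the secondary, ester-flanked one, leaving the C2 hydroxyl free.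

Step 3
Reactants: 3 methyl (S)-2-hydroxy-3-[(triisopropylsilyl)oxy]propanoate; 4 4-allyl-2,6-dimethoxyphenol
Product: 5 methyl (R)-2-(4-allyl-2,6-dimethoxyphenoxy)-3-[(triisopropylsilyl)oxy]propanoate
Conditions: 4 (1.2 equiv), PPh3 (1.3 equiv), DIAD (1.3 equiv), THF, 0 °C → rt
Reagents that add atoms: none
Why: Mitsunobu etherification of an α-hydroxy ester with a phenol proceeds by SN2 displacement of the alkoxyphosphonium group, so the (S)-carbinol should be inverted cleanly to the (R)-aryl ether that becomes C8.

Step 4
Reactants: 6 5-bromo-1,2,3-trimethoxybenzene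
Product: 7 3,4,5-trimethoxyphenylmagnesium bromide (about 1 M solution in THF, titrated)
Conditions: Mg turnings (1.2 equiv), I2 (cat.), THF, 45 °C then rt
Reagents that add atoms: magnesium, [Mg]
Why: Grignard formation by magnesium insertion into an electron-rich aryl bromide is routine in THF, and the methoxy groups are inert.

Step 5
Reactants: 5 methyl (R)-2-(4-allyl-2,6-dimethoxyphenoxy)-3-[(triisopropylsilyl)oxy]propanoate
Product: 8 (R)-2-(4-allyl-2,6-dimethoxyphenoxy)-3-[(triisopropylsilyl)oxy]propanal (crude, kept cold, used at once)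
Conditions: i-Bu2AlH (1.1 equiv, 1 M in toluene), CH2Cl2, −78 °C; MeOH at −78 °C, then aq. KNaC4H4O6 (Rochelle salt); cold extraction, no chromatography
Reagents that add atoms: none
Why: Partial reduction of an α-alkoxy ester with i-Bu2AlH at −78 °C should stop at the aluminium hemiacetal, which is stabilised by the α-aryloxy oxygen and releases the aldehyde only on work-up; the allyl group and silyl ether are inert and the cold, non-basic handling should preserve C8.

Step 6
Reactants: 8 (R)-2-(4-allyl-2,6-dimethoxyphenoxy)-3-[(triisopropylsilyl)oxy]propanal; 7 3,4,5-trimethoxyphenylmagnesium bromide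
Product: 9 (1R,2R)-2-(4-allyl-2,6-dimethoxyphenoxy)-1-(3,4,5-trimethoxyphenyl)-3-[(triisopropylsilyl)oxy]propan-1-ol
Conditions: 8, MgBr2·OEt2 (2 equiv), CH2Cl2, −78 °C, 20 min; then 7 (1.5 equiv, about 1 M in THF) dropwise, −78 → −40 °C; aq. NH4Cl
Reagents that add atoms: none
Why: MgBr2·OEt2 in dichloromethane is expected to bind the aldehyde oxygen and the C8 ether oxygen of 8 in a five-membered chelate, assisted by a flanking methoxy group of ring B, which holds the C8–O bond syn-periplanar to the C7 carbonyl; the aryl group of 7 then adds to C7 from the face bearing the C8 hydrogen, opposite the silyloxymethyl arm, and work-up gives the carbinol. The closest known reaction type is the Cram-chelate addition of Grignard reagents to α-alkoxy aldehydes pre-complexed with MgBr2. No ring is closed; one skeletal bond, C7 to C1 of ring A, is formed. The new C7 centre is controlled by the existing (R)-C8 centre through the chelate, which from the (R)-aldehyde should give the 1,2-syn (threo, 7R,8R) alcohol. The step needs syn selectivity over the Felkin–Anh (erythro) mode and no loss of C8 integrity. Syn selectivity is secured by the chelating aryloxy and methoxy oxygens, the weakly coordinating solvent and the bulky triisopropylsilyl ether, which does not coordinate and so shuts off a competing six-membered chelate through O9; C8 integrity is secured by the low temperature, the modest basicity of the aryl Grignard reagent and the use of freshly made aldehyde.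

Step 7
Reactants: 9 (1R,2R)-2-(4-allyl-2,6-dimethoxyphenoxy)-1-(3,4,5-trimethoxyphenyl)-3-[(triisopropylsilyl)oxy]propan-1-ol
Product: 10 (1R,2R)-2-(4-allyl-2,6-dimethoxyphenoxy)-1-(3,4,5-trimethoxyphenyl)propane-1,3-diol
Conditions: n-Bu4NF (1.2 equiv), THF, 0 °C → rt
Reagents that add atoms: none
Why: Fluoride-mediated desilylation cleaves only the Si–O bond; the aryl ethers, the allyl group and both stereocentres are not affected.

Step 8
Reactants: 10 (1R,2R)-2-(4-allyl-2,6-dimethoxyphenoxy)-1-(3,4,5-trimethoxyphenyl)propane-1,3-diol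
Product: 11 (2R,3R)-2-(4-allyl-2,6-dimethoxyphenoxy)-3-hydroxy-3-(3,4,5-trimethoxyphenyl)propyl acetate (target, CNP0079124.1)
Conditions: AcCl (1.1 equiv), 2,4,6-collidine (2 equiv), CH2Cl2, −78 °C; neutral work-up
Reagents that add atoms: acetyl chloride, CC(Cl)=O
Why: Selective acylation with acetyl chloride and collidine at −78 °C should acetylate the primary C9 hydroxyl much faster than the secondary benzylic C7 hydroxyl, which is also shielded by ring A and the neighbouring aryloxy group; the neutral work-up avoids acetyl migration.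

**Compound list**

1 | methyl (S)-2,2-dimethyl-1,3-dioxolane-4-carboxylate | COC(=O)[C@@H]1COC(C)(C)O1 | starting material
2 | methyl (S)-2,3-dihydroxypropanoate | COC(=O)[C@@H](O)CO | intermediate
3 | methyl (S)-2-hydroxy-3-[(triisopropylsilyl)oxy]propanoate | COC(=O)[C@@H](O)CO[Si](C(C)C)(C(C)C)C(C)C | intermediate
4 | 4-allyl-2,6-dimethoxyphenol | C=CCc1cc(OC)c(O)c(OC)c1 | starting material
5 | methyl (R)-2-(4-allyl-2,6-dimethoxyphenoxy)-3-[(triisopropylsilyl)oxy]propanoate | C=CCc1cc(OC)c(O[C@H](CO[Si](C(C)C)(C(C)C)C(C)C)C(=O)OC)c(OC)c1 | intermediate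
6 | 5-bromo-1,2,3-trimethoxybenzene | COc1cc(Br)cc(OC)c1OC | starting material
7 | 3,4,5-trimethoxyphenylmagnesium bromide | COc1cc([Mg]Br)cc(OC)c1OC | intermediate
8 | (R)-2-(4-allyl-2,6-dimethoxyphenoxy)-3-[(triisopropylsilyl)oxy]propanal | C=CCc1cc(OC)c(O[C@H](CO[Si](C(C)C)(C(C)C)C(C)C)C=O)c(OC)c1 | intermediate
9 | (1R,2R)-2-(4-allyl-2,6-dimethoxyphenoxy)-1-(3,4,5-trimethoxyphenyl)-3-[(triisopropylsilyl)oxy]propan-1-ol | C=CCc1cc(OC)c(O[C@H](CO[Si](C(C)C)(C(C)C)C(C)C)[C@H](O)c2cc(OC)c(OC)c(OC)c2)c(OC)c1 | intermediate
10 | (1R,2R)-2-(4-allyl-2,6-dimethoxyphenoxy)-1-(3,4,5-trimethoxyphenyl)propane-1,3-diol | C=CCc1cc(OC)c(O[C@H](CO)[C@H](O)c2cc(OC)c(OC)c(OC)c2)c(OC)c1 | intermediate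
11 | (2R,3R)-2-(4-allyl-2,6-dimethoxyphenoxy)-3-hydroxy-3-(3,4,5-trimethoxyphenyl)propyl acetate | C=CCc1cc(OC)c(O[C@H](COC(C)=O)[C@H](O)c2cc(OC)c(OC)c(OC)c2)c(OC)c1 | target

**Step count**

Total steps: 8. Longest linear sequence: 7 steps (steps 1, 2, 3, 5, 6, 7, 8 from compound 1); step 4 is a one-step side branch.

**Steps most likely to fail**

Step 6 (key step). Facial selectivity may be poor: the aryl ether oxygen is a weak donor and THF brought in with the Grignard reagent competes for magnesium, so the open Felkin–Anh mode may intrude and erode the syn preference. Fallback: set out from 8 and 7 and run the addition with no demand on selectivity (THF, −78 °C). This would give 9 mixed with its C7 epimer (1S,2R)-2-(4-allyl-2,6-dimethoxyphenoxy)-1-(3,4,5-trimethoxyphenyl)-3-[(triisopropylsilyl)oxy]propan-1-ol F1. The mixture is oxidised with Dess–Martin periodinane (NaHCO3-buffered, CH2Cl2, 0 °C) to the single ketone (R)-2-(4-allyl-2,6-dimethoxyphenoxy)-1-(3,4,5-trimethoxyphenyl)-3-[(triisopropylsilyl)oxy]propan-1-one F2. Reduction with LiBH(s-Bu)3 in THF at −78 °C follows; under Felkin–Anh control (aryloxy group anti to the incoming hydride, hydride passing the C8 hydrogen) this should give the threo alcohol, and the route is rejoined at 9.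

Step 5. Reduction may run past the aldehyde to the primary alcohol, or C8 may partly epimerise during work-up and handling of the sensitive α-aryloxy aldehyde. Fallback: set out from 5 and reduce the ester fully with LiBH4 (THF, 0 °C → rt) to (S)-2-(4-allyl-2,6-dimethoxyphenoxy)-3-[(triisopropylsilyl)oxy]propan-1-ol F3. The descriptor changes only through CIP priorities; the geometry is unchanged. F3 is oxidised with Dess–Martin periodinane (NaHCO3-buffered, CH2Cl2, 0 °C) under non-basic conditions, and the route is rejoined at 8.

Step 3. With the di-ortho-substituted phenol the etherification may be slow, so elimination of the activated alcohol or its capture by the reduced azodicarboxylate may compete. Fallback: set out from 3 and convert the hydroxyl with Tf2O and 2,6-lutidine (CH2Cl2, −78 °C) into methyl (S)-3-[(triisopropylsilyl)oxy]-2-{[(trifluoromethyl)sulfonyl]oxy}propanoate F4. F4 is displaced by phenol 4 with K2CO3 in MeCN (−20 → 0 °C); SN2 substitution of an α-triflyloxy ester by a phenoxide occurs with inversion, and the route is rejoined at 5.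

**Further compounds**

F1 | step 6 | (1S,2R)-2-(4-allyl-2,6-dimethoxyphenoxy)-1-(3,4,5-trimethoxyphenyl)-3-[(triisopropylsilyl)oxy]propan-1-ol | C=CCc1cc(OC)c(O[C@H](CO[Si](C(C)C)(C(C)C)C(C)C)[C@@H](O)c2cc(OC)c(OC)c(OC)c2)c(OC)c1
F2 | step 6 | (R)-2-(4-allyl-2,6-dimethoxyphenoxy)-1-(3,4,5-trimethoxyphenyl)-3-[(triisopropylsilyl)oxy]propan-1-one | C=CCc1cc(OC)c(O[C@H](CO[Si](C(C)C)(C(C)C)C(C)C)C(=O)c2cc(OC)c(OC)c(OC)c2)c(OC)c1
F3 | step 5 | (S)-2-(4-allyl-2,6-dimethoxyphenoxy)-3-[(triisopropylsilyl)oxy]propan-1-ol | C=CCc1cc(OC)c(O[C@H](CO[Si](C(C)C)(C(C)C)C(C)C)CO)c(OC)c1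
F4 | step 3 | methyl (S)-3-[(triisopropylsilyl)oxy]-2-{[(trifluoromethyl)sulfonyl]oxy}propanoate | COC(=O)[C@@H](OS(=O)(=O)C(F)(F)F)CO[Si](C(C)C)(C(C)C)C(C)C
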